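Compound numbers are those of the steps and of the compound list below.

## Analysis of the target

Target 34 is a 2,3,4,7-tetrahydrooxepine, numbered O1, C2, C3, C4, C5=C6, C7. C2 is fully substituted and carries the ring oxygen, a free carboxylic acid and a CH2C(=O)Ar arm whose aryl group is 2,5-dihydroxyphenyl. C6 carries a (3E)-4-methylpent-3-enyl chain whose terminal allylic oxygen is acylated by (E)-4-hydroxycinnamic acid. C2 (R) is the only stereocentre, so no relative configuration has to be set, but as a tetrasubstituted ether carbon it cannot be corrected later by epimerisation. O1 is β to the aryl ketone, so a base can expel it from the ketone enolate and open the ring. The hydroquinone is easily oxidised, the cinnamate is an allylic ester open to nucleophiles, and both trisubstituted alkenes are sensitive to strong acid. The hard points are the seven-membered ether whose oxygen sits on a hindered quaternary carbon, the exact placement of the ring alkene at C5=C6 with the chain on C6, and the distinction between the carboxyl group on C2 and the one in its CH2 arm. The strategy rests on two features: O1, C2, C3, C4, C5 and C7 form a dihydropyran whose enol-ether carbons are C5 and C7, with C6 as a single inserted carbon; and C1, C2, O1 and the CH2CO arm are the skeleton of malic acid with C3 as an added substituent.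

## Retrosynthetic reasoning

34 to 33. Only protecting groups are removed: three aryl silyl ethers and the silylethyl ester. The free acid, the phenols and the base-labile β-alkoxy ketone are therefore unveiled together in the last operation, by fluoride, and never meet an organometallic or a Lewis acid.

33 to 29 and 32. The acyl C–O bond of the allylic cinnamate is cut. The enoate is introduced late because it would not survive the ester hydrolysis, the zinc reagents or palladium that come before; forward, a carbodiimide esterification of primary allylic alcohol 29 with acid 32 (from 30) is needed, after selective release of that alcohol from its triethylsilyl ether in 28.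

28 to 23 and 25. The bond between the ketone carbon and the arene is cut, which makes the hydroquinone ring available from 24 as the metalated bis-silyl ether 27. The ketone is formed only after the steps that would reduce or enolise it. Forward, acid chloride 23 has to be acylated by an aryl nucleophile that leaves the hindered silylethyl ester alone; 23 comes from methyl ester 21 through acid 22, so the two carboxyl groups must differ as methyl and silylethyl esters.

21 to 16 and 19. The sp2–sp3 bond between C6 and the chain is cut. A vinyl bromide at C6 (16) fixes the position of the ring alkene, and the chain comes as zinc reagent 20 from bromide 19, made by E-selective allylic oxidation of 17 to 18 and silylation. A cross-coupling is chosen over carbonyl olefination because the ring alkene then never has to be formed regioselectively.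

16 to 15 to 13 to 11 and 12. This is the key disconnection. C7 of 16 is taken back to the mixed acetal 15, and 15 to the cyclopropane 13 by reconnecting C5 to C7; removing C6 then leaves dihydropyran 11 and the carbene source 12. The seven-membered ring is thus never closed by cyclisation onto the hindered oxygen; it is obtained by cleaving the shared bond of a bicycle built on a six-membered ring. The halogen left on C6 is the coupling handle, and C2 is remote and not touched. Forward, ionisation must occur by loss of the endo bromide with capture of the cation at C7.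

11 to 9 to 7. The enol ether is taken back to lactol 9, and the C5–C7 bond is cut, so that C7 comes from linear hydroformylation of the allyl group of 7. This delivers the aldehyde oxidation level directly, and the tertiary hydroxyl closes the six-membered lactol by itself.

7 to 6 to 5 to 2 and 3; 2 to 1. The C2–C3 bond is cut. D-malic acid 1 supplies C1, C2, O1 and the acetic arm with the right configuration. Its tert-butyl acetal 2 is alkylated as the dianion 4 with allyl bromide 3, with retention at C2. Opening the acetal ring of 5 with a silylethyl alkoxide while the side-chain acid is still a carboxylate gives 6 and settles the two carboxyl groups before the methyl ester of 7 is made.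

## Alternatives that were turned down

Alternative 1: The O1–C2 bond is cut, which leads to the open-chain hydroxy enone A1, a Z-allylic alcohol tethered to an (E)-aroylacrylate. Forward, the C7 hydroxyl would add to C2 of the enone in a seven-membered oxa-Michael closure to give A2, which is the same compound as 28. In its favour: it probably follows the biosynthesis, it is convergent, and it forms the ether bond and C2 in one step; in step count it is stronger than the chosen route. Against it: the C2 stereocentre would be created in that step with nothing in A1 to bias the face. A chiral catalyst would have to control a β,β-disubstituted acceptor, a tetrasubstituted ether centre and a seven-membered ring at once. The addition is also reversible, the reverse reaction being the one that threatens the target, so selectivity could erode towards the racemate. A Z-trisubstituted allylic alcohol would have to be made with full control of geometry. The chosen strategy takes C2 from the chiral pool before the ring exists and pays for that certainty with a longer linear sequence.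

Alternative 2: The O1–C7 bond is cut, which leads to the hydroxy diazoketone A3. Forward, Rh2(OAc)4 would generate a carbenoid at C7 into which the tertiary hydroxyl inserts, giving oxepan-3-one A4 with the ketone at C6. In its favour: O–H insertion is fast, neutral and works on hindered alcohols, and C2 can come from the same chiral-pool source, so on ring formation and stereocontrol it is as strong as the chosen route. Against it: A4 carries a ketone where the target has a substituted alkene. The alkene would have to come from an enol triflate, and its position depends on selective enolisation towards C5 and not C7. Carbenoid C–H insertion at C3 to a cyclopentanone competes. A3 needs selective activation of one carboxyl group among several, and the aryl ketone has to travel as a dioxolane that is removed by acid late. The chosen route places the double bond and the halogen on C6 as a direct consequence of the mechanism. In return it gives up the earlier introduction of the aryl group that alternative 2 allows.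

Alternative 3: The C6–C7 bond is cut, which leads to A5, the methoxymethyl ether of the C2 oxygen carrying a Z-vinylsilane. Forward, SnCl4 would ionise the acetal and the vinylsilane would attack the O1=CH2 cation through its silicon-bearing carbon, giving the fully silylated target A6, which is the same compound as 33. In its favour: ipso substitution fixes the position and geometry of the ring alkene as firmly as the vinyl bromide does in the chosen route, and the key step lands one step from the target, so it is the strongest of all in convergence. Against it: a strong Lewis acid would act on the most elaborate intermediate, which carries aryl silyl ethers, a silylethyl ester, an ionisable allylic cinnamate and a second trisubstituted alkene. The oxocarbenium ion sits on an oxygen bound to an electron-poor quaternary carbon, so protodesilylation and chloride capture compete with a seven-membered closure. The Z-trisubstituted vinylsilane and the acetal on a hindered tertiary hydroxy ester are both laborious to make. The chosen route takes its risk early, on a small bicyclic diester that is cheap to remake.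

Key step: step 8

Remark on the chemistry: lactol 9, cyclopropane 13 and acetal 15 are expected as mixtures of epimers at centres that steps 6, 8 and 9 respectively remove; one epimer of each is drawn and the mixtures are carried on.

## Route

Step 1
Reactants: 1 D-malic acid
Product: 2 [(2R,4R)-2-tert-butyl-5-oxo-1,3-dioxolan-4-yl]acetic acid (cis isomer)
Conditions: t-BuCHO, TsOH·H2O (cat.), H2SO4 (cat.), pentane, reflux, Dean–Stark; recrystallisation
Reagents that add atoms: pivalaldehyde, CC(C)(C)C=O
Why: Acid-catalysed acetalisation of the α-hydroxy acid unit gives the dioxolanone; the new acetal centre settles cis to the CH2CO2H arm under thermodynamic control and the cis isomer is purified by crystallisation.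

Step 2
Reactants: 2 [(2R,4R)-2-tert-butyl-5-oxo-1,3-dioxolan-4-yl]acetic acid; 3 allyl bromide
Product: 5 [(2R,4R)-2-tert-butyl-5-oxo-4-(prop-2-en-1-yl)-1,3-dioxolan-4-yl]acetic acid, via dilithium enolate carboxylate 4 (not isolated)
Conditions: LiHMDS (2.2 equiv), THF, −78 °C; 3, −78 to −20 °C; aq. HCl work-up
Reagents that add atoms: none
Why: Enolate alkylation by self-regeneration of the stereocentre: the tert-butyl group blocks one face of the planar enolate, so the allyl group enters trans to it and takes the place of the former hydrogen, which fixes C2 as R. The carboxylate keeps the CH2 arm from being deprotonated, so β-elimination of the acetal oxygen is avoided.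

Step 3
Reactants: 5 [(2R,4R)-2-tert-butyl-5-oxo-4-(prop-2-en-1-yl)-1,3-dioxolan-4-yl]acetic acid
Product: 6 (3R)-3-hydroxy-3-{[2-(trimethylsilyl)ethoxy]carbonyl}hex-5-enoic acid
Conditions: Me3SiCH2CH2OH (6 equiv), n-BuLi (4 equiv), THF, −20 to 0 °C; aq. HCl work-up
Reagents that add atoms: 2-(trimethylsilyl)ethanol, C[Si](C)(C)CCO
Why: Alkoxide acyl substitution opens the activated dioxolanone carbonyl and the hemiacetal alkoxide loses pivalaldehyde, which frees the tertiary hydroxyl. The side-chain acid is a carboxylate and is neither esterified nor enolised, so the two carboxyl groups become different in this step.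

Step 4
Reactants: 6 (3R)-3-hydroxy-3-{[2-(trimethylsilyl)ethoxy]carbonyl}hex-5-enoic acid
Product: 7 4-methyl 1-[2-(trimethylsilyl)ethyl] (2R)-2-hydroxy-2-(prop-2-en-1-yl)butanedioate
Conditions: MeI, KHCO3, DMF, rt
Reagents that add atoms: iodomethane, CI
Why: O-Alkylation of the carboxylate by an SN2 reaction; the hindered tertiary hydroxyl is not alkylated under bicarbonate.

Step 5
Reactants: 7 4-methyl 1-[2-(trimethylsilyl)ethyl] (2R)-2-hydroxy-2-(prop-2-en-1-yl)butanedioate
Product: 9 2-(trimethylsilyl)ethyl (2R)-6-hydroxy-2-(2-methoxy-2-oxoethyl)oxane-2-carboxylate (both anomers), via hydroxy aldehyde 8 (not isolated)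
Conditions: Rh(acac)(CO)2 (1 mol %), BiPhePhos (3 mol %), CO/H2 (1:1, 5 bar), toluene, 60 °C
Reagents that add atoms: carbon monoxide, [C-]#[O+]
Why: Rhodium-catalysed hydroformylation with a wide-bite-angle bisphosphite puts the formyl group on the terminal carbon, and the δ-hydroxy aldehyde closes to the six-membered lactol. The anomeric centre is not controlled and is removed in step 6.

Step 6
Reactants: 9 2-(trimethylsilyl)ethyl (2R)-6-hydroxy-2-(2-methoxy-2-oxoethyl)oxane-2-carboxylate
Product: 11 2-(trimethylsilyl)ethyl (2R)-2-(2-methoxy-2-oxoethyl)-3,4-dihydro-2H-pyran-2-carboxylate, via anomeric mesylate 10 (not isolated)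
Conditions: MsCl, Et3N, CH2Cl2, 0 °C to reflux
Reagents that add atoms: none
Why: Sulfonylation of the lactol hydroxyl and amine-assisted elimination through the oxocarbenium ion is the standard dehydration of 2-deoxy lactols to cyclic enol ethers. Triethylamine is too weak to enolise the ester arm.

Step 7
Reactants: 11 2-(trimethylsilyl)ethyl (2R)-2-(2-methoxy-2-oxoethyl)-3,4-dihydro-2H-pyran-2-carboxylate; 12 bromoform
Product: 13 2-(trimethylsilyl)ethyl (1R,3R,6S)-7,7-dibromo-3-(2-methoxy-2-oxoethyl)-2-oxabicyclo[4.1.0]heptane-3-carboxylate (with its (1S,3R,6R) diastereomer)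
Conditions: CHBr3 (4 equiv), 50% aq. NaOH, BnEt3NCl (10 mol %), CH2Cl2, 0 °C, vigorous stirring; crude product used at once
Reagents that add atoms: none
Why: Phase-transfer generation of dibromocarbene and its concerted [2+1] addition to the electron-rich enol ether gives a cis-fused cyclopropane on either face; both diastereomers serve. Two-phase conditions are preferred to a soluble alkoxide because O1 is β to the methyl ester carbonyl and a strong base in solution could open the ring by E1cB elimination.

Step 8
Reactants: 13 2-(trimethylsilyl)ethyl (1R,3R,6S)-7,7-dibromo-3-(2-methoxy-2-oxoethyl)-2-oxabicyclo[4.1.0]heptane-3-carboxylate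
Product: 15 2-(trimethylsilyl)ethyl (2R,7S)-6-bromo-7-methoxy-2-(2-methoxy-2-oxoethyl)-2,3,4,7-tetrahydrooxepine-2-carboxylate (with its 7R epimer), via bromoallyl oxocarbenium ion 14 (not isolated)
Conditions: AgOTf (1.5 equiv), 2,6-di-tert-butyl-4-methylpyridine (2 equiv), MeOH–CH2Cl2 (1:1), 0 °C to rt, dark
Reagents that add atoms: methanol, CO
Why: Silver ion pulls off the endo bromide while the C5–C7 bond opens in a disrotatory two-electron electrocyclic process, which gives a 2-bromoallyl cation over C5–C6–C7 that the ring oxygen stabilises as an oxocarbenium ion at C7. The closest known reaction type is the silver-assisted solvolytic ring expansion of gem-dibromocyclopropanes fused to cyclic enol ethers, which gives 2-bromo-oxepine acetals. The seven-membered ring is not closed by cyclisation: it results from cleavage of the bond shared by the two rings of the bicyclo[4.1.0] system, so no medium-ring closure has to compete with other pathways. Methanol adds at C7, where oxygen concentrates the positive charge, and not at C5. The new acetal centre at C7 is not controlled and is removed in step 9; no lasting stereocentre is formed and the remote quaternary C2 is not involved. The step needs ionisation to win over base-induced loss of HBr to a cyclopropene, which would lead to ring-retained bromomethylene pyrans, and over proton loss from the cation to a bromodiene. The absence of strong base, the halophilic silver ion and the large excess of methanol secure this. The hindered pyridine takes up the triflic acid so that the acetal and the two esters are not exposed to acid in methanol.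

Step 9
Reactants: 15 2-(trimethylsilyl)ethyl (2R,7S)-6-bromo-7-methoxy-2-(2-methoxy-2-oxoethyl)-2,3,4,7-tetrahydrooxepine-2-carboxylate
Product: 16 2-(trimethylsilyl)ethyl (2R)-6-bromo-2-(2-methoxy-2-oxoethyl)-2,3,4,7-tetrahydrooxepine-2-carboxylate
Conditions: Et3SiH (3 equiv), BF3·OEt2 (1.5 equiv), CH2Cl2, −78 to −20 °C
Reagents that add atoms: none
Why: Lewis-acid ionisation of the acetal and hydride transfer from the silane to C7 (ionic reduction, as in reductive Ferrier reactions) makes C7 a methylene group; both acetal epimers converge and the vinyl bromide is untouched.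

Step 10
Reactants: 17 5-bromo-2-methylpent-2-ene
Product: 18 (2E)-5-bromo-2-methylpent-2-en-1-ol
Conditions: SeO2 (0.5 equiv), t-BuOOH (3 equiv), CH2Cl2, rt
Reagents that add atoms: selenium dioxide, O=[Se]=O; tert-butyl hydroperoxide, CC(C)(C)OO (terminal oxidant that keeps selenium in turnover)
Why: Allylic oxidation by an ene reaction and [2,3]-sigmatropic shift attacks the methyl group trans to the chain of a gem-dimethyl alkene, which gives the E-allylic alcohol; any enal formed by over-oxidation is separated.

Step 11
Reactants: 18 (2E)-5-bromo-2-methylpent-2-en-1-ol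
Product: 19 {[(2E)-5-bromo-2-methylpent-2-en-1-yl]oxy}triethylsilane
Conditions: Et3SiCl, imidazole, CH2Cl2, 0 °C
Reagents that add atoms: chlorotriethylsilane, CC[Si](CC)(CC)Cl
Why: Standard silylation of a primary alcohol; the triethylsilyl ether can later be removed by mild acid in the presence of aryl silyl ethers.

Step 12
Reactants: 19 {[(2E)-5-bromo-2-methylpent-2-en-1-yl]oxy}triethylsilane; 16 2-(trimethylsilyl)ethyl (2R)-6-bromo-2-(2-methoxy-2-oxoethyl)-2,3,4,7-tetrahydrooxepine-2-carboxylate
Product: 21 2-(trimethylsilyl)ethyl (2R)-2-(2-methoxy-2-oxoethyl)-6-{(3E)-4-methyl-5-[(triethylsilyl)oxy]pent-3-en-1-yl}-2,3,4,7-tetrahydrooxepine-2-carboxylate, via alkylzinc bromide 20 (not isolated)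
Conditions: 19, Zn dust, I2 (5 mol %), DMA, 70 °C; then 16, Pd(dppf)Cl2·CH2Cl2 (5 mol %), THF, 50 °C
Reagents that add atoms: none
Why: Zinc insertion into the primary C–Br bond and Negishi sp3–sp2 coupling with the vinyl bromide; the wide bite angle of dppf favours reductive elimination over β-hydride elimination, and the organozinc leaves both esters intact. The ring alkene stays at C5=C6 and the E geometry of the chain is not touched.

Step 13
Reactants: 21 2-(trimethylsilyl)ethyl (2R)-2-(2-methoxy-2-oxoethyl)-6-{(3E)-4-methyl-5-[(triethylsilyl)oxy]pent-3-en-1-yl}-2,3,4,7-tetrahydrooxepine-2-carboxylate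
Product: 22 [(2R)-6-{(3E)-4-methyl-5-[(triethylsilyl)oxy]pent-3-en-1-yl}-2-{[2-(trimethylsilyl)ethoxy]carbonyl}-2,3,4,7-tetrahydrooxepin-2-yl]acetic acid
Conditions: Me3SnOH (6 equiv), ClCH2CH2Cl, 70 °C; cold dilute HCl wash
Reagents that add atoms: trimethyltin hydroxide, C[Sn](C)(C)O
Why: Trimethyltin hydroxide cleaves methyl esters selectively by acyl substitution under nearly neutral conditions; the silylethyl ester on the quaternary carbon is far more hindered, and no free base is present to open the ring by β-elimination.

Step 14
Reactants: 22 [(2R)-6-{(3E)-4-methyl-5-[(triethylsilyl)oxy]pent-3-en-1-yl}-2-{[2-(trimethylsilyl)ethoxy]carbonyl}-2,3,4,7-tetrahydrooxepin-2-yl]acetic acid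
Product: 23 2-(trimethylsilyl)ethyl (2R)-2-(2-chloro-2-oxoethyl)-6-{(3E)-4-methyl-5-[(triethylsilyl)oxy]pent-3-en-1-yl}-2,3,4,7-tetrahydrooxepine-2-carboxylate
Conditions: 1-chloro-N,N,2-trimethylprop-1-en-1-amine (1.3 equiv), CH2Cl2, 0 °C to rt; evaporation, used crude
Reagents that add atoms: 1-chloro-N,N,2-trimethylprop-1-en-1-amine, CC(C)=C(Cl)N(C)C
Why: The α-chloroenamine turns the acid into its chloride without releasing HCl, so the silyl ether, the silylethyl ester and the alkenes are not exposed to acid.

Step 15
Reactants: 24 2-bromobenzene-1,4-diol (bromohydroquinone)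
Product: 25 2-bromo-1,4-bis[(tert-butyldimethylsilyl)oxy]benzene
Conditions: TBSCl (2.4 equiv), imidazole, DMF, rt
Reagents that add atoms: tert-butyldimethylsilyl chloride, CC(C)(C)[Si](C)(C)Cl
Why: Standard silylation of both phenols, which also protects the hydroquinone against oxidation.

Step 16
Reactants: 25 2-bromo-1,4-bis[(tert-butyldimethylsilyl)oxy]benzene; 23 2-(trimethylsilyl)ethyl (2R)-2-(2-chloro-2-oxoethyl)-6-{(3E)-4-methyl-5-[(triethylsilyl)oxy]pent-3-en-1-yl}-2,3,4,7-tetrahydrooxepine-2-carboxylate
Product: 28 2-(trimethylsilyl)ethyl (2R)-2-(2-{2,5-bis[(tert-butyldimethylsilyl)oxy]phenyl}-2-oxoethyl)-6-{(3E)-4-methyl-5-[(triethylsilyl)oxy]pent-3-en-1-yl}-2,3,4,7-tetrahydrooxepine-2-carboxylate, via aryllithium 26 (not isolated), via arylzinc chloride 27 (not isolated)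
Conditions: 25 (1.5 equiv), n-BuLi, THF, −78 °C, 15 min; ZnCl2 (THF), −78 to 0 °C; then 23, Pd(PPh3)4 (5 mol %), THF, 0 °C to rt
Reagents that add atoms: none
Why: Negishi acylation: the acid chloride adds oxidatively to zerovalent palladium, the arylzinc transmetalates and reductive elimination gives the ketone, while the arylzinc does not attack the esters. Bromine–lithium exchange at −78 °C and immediate transmetalation to zinc keep the ortho-silyloxy aryllithium from silyl migration.

Step 17
Reactants: 28 2-(trimethylsilyl)ethyl (2R)-2-(2-{2,5-bis[(tert-butyldimethylsilyl)oxy]phenyl}-2-oxoethyl)-6-{(3E)-4-methyl-5-[(triethylsilyl)oxy]pent-3-en-1-yl}-2,3,4,7-tetrahydrooxepine-2-carboxylate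
Product: 29 2-(trimethylsilyl)ethyl (2R)-2-(2-{2,5-bis[(tert-butyldimethylsilyl)oxy]phenyl}-2-oxoethyl)-6-[(3E)-5-hydroxy-4-methylpent-3-en-1-yl]-2,3,4,7-tetrahydrooxepine-2-carboxylate
Conditions: PPTS (0.2 equiv), MeOH–CH2Cl2, 0 °C
Reagents that add atoms: none
Why: Mild acid methanolysis removes the primary alkyl triethylsilyl ether; aryl tert-butyldimethylsilyl ethers and the silylethyl ester are stable to these conditions.

Step 18
Reactants: 30 (2E)-3-(4-hydroxyphenyl)prop-2-enoic acid (p-coumaric acid)
Product: 32 (2E)-3-{4-[(tert-butyldimethylsilyl)oxy]phenyl}prop-2-enoic acid, via bis-silylated coumarate 31 (not isolated)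
Conditions: TBSCl (2.5 equiv), imidazole, DMF, rt; then AcOH–THF–H2O, rt
Reagents that add atoms: tert-butyldimethylsilyl chloride, CC(C)(C)[Si](C)(C)Cl
Why: Silylation of phenol and acid followed by selective hydrolysis of the far more labile silyl ester leaves the phenol protected and the acid free.

Step 19
Reactants: 29 2-(trimethylsilyl)ethyl (2R)-2-(2-{2,5-bis[(tert-butyldimethylsilyl)oxy]phenyl}-2-oxoethyl)-6-[(3E)-5-hydroxy-4-methylpent-3-en-1-yl]-2,3,4,7-tetrahydrooxepine-2-carboxylate; 32 (2E)-3-{4-[(tert-butyldimethylsilyl)oxy]phenyl}prop-2-enoic acid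
Product: 33 2-(trimethylsilyl)ethyl (2R)-2-(2-{2,5-bis[(tert-butyldimethylsilyl)oxy]phenyl}-2-oxoethyl)-6-{(3E)-5-[((2E)-3-{4-[(tert-butyldimethylsilyl)oxy]phenyl}prop-2-enoyl)oxy]-4-methylpent-3-en-1-yl}-2,3,4,7-tetrahydrooxepine-2-carboxylate
Conditions: 32 (1.3 equiv), EDC·HCl, DMAP, CH2Cl2, 0 °C to rt
Reagents that add atoms: none
Why: Steglich esterification of an unhindered primary allylic alcohol; the conditions are only weakly basic, so the β-alkoxy ketone is not enolised.

Step 20
Reactants: 33 2-(trimethylsilyl)ethyl (2R)-2-(2-{2,5-bis[(tert-butyldimethylsilyl)oxy]phenyl}-2-oxoethyl)-6-{(3E)-5-[((2E)-3-{4-[(tert-butyldimethylsilyl)oxy]phenyl}prop-2-enoyl)oxy]-4-methylpent-3-en-1-yl}-2,3,4,7-tetrahydrooxepine-2-carboxylate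
Product: 34 (2R)-2-[2-(2,5-dihydroxyphenyl)-2-oxoethyl]-6-[(3E)-5-{[(2E)-3-(4-hydroxyphenyl)prop-2-enoyl]oxy}-4-methylpent-3-en-1-yl]-2,3,4,7-tetrahydrooxepine-2-carboxylic acid (CNP0602535.1)
Conditions: TASF (6 equiv), DMF, 0 °C to rt; dilute HCl work-up to pH 3
Reagents that add atoms: none
Why: Fluoride cleaves the three aryl silyl ethers and fragments the silylethyl ester to ethene and the carboxylate in one operation. The anhydrous, weakly basic fluoride source is chosen to limit enolisation of the β-alkoxy ketone.

## Compound list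

1 | D-malic acid, (2R)-2-hydroxybutanedioic acid | O[C@H](CC(=O)O)C(=O)O | starting material
2 | [(2R,4R)-2-tert-butyl-5-oxo-1,3-dioxolan-4-yl]acetic acid | CC(C)(C)[C@H]1OC(=O)[C@@H](CC(=O)O)O1 | intermediate
3 | allyl bromide | C=CCBr | starting material
4 | dilithium enolate carboxylate of 2 | [Li+].[Li+].CC(C)(C)[C@H]1OC([O-])=C(CC(=O)[O-])O1 | intermediate (not isolated)
5 | [(2R,4R)-2-tert-butyl-5-oxo-4-(prop-2-en-1-yl)-1,3-dioxolan-4-yl]acetic acid | CC(C)(C)[C@H]1OC(=O)[C@@](CC=C)(CC(=O)O)O1 | intermediate
6 | (3R)-3-hydroxy-3-{[2-(trimethylsilyl)ethoxy]carbonyl}hex-5-enoic acid | C=CC[C@@](CC(=O)O)(C(=O)OCC[Si](C)(C)C)O | intermediate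
7 | 4-methyl 1-[2-(trimethylsilyl)ethyl] (2R)-2-hydroxy-2-(prop-2-en-1-yl)butanedioate | C=CC[C@@](CC(=O)OC)(C(=O)OCC[Si](C)(C)C)O | intermediate
8 | 4-methyl 1-[2-(trimethylsilyl)ethyl] (2R)-2-hydroxy-2-(4-oxobutyl)butanedioate | O=CCCC[C@@](CC(=O)OC)(C(=O)OCC[Si](C)(C)C)O | intermediate (not isolated)
9 | 2-(trimethylsilyl)ethyl (2R)-6-hydroxy-2-(2-methoxy-2-oxoethyl)oxane-2-carboxylate, both anomers | OC1CCC[C@@](CC(=O)OC)(C(=O)OCC[Si](C)(C)C)O1 | intermediate
10 | 2-(trimethylsilyl)ethyl (2R)-6-(methanesulfonyloxy)-2-(2-methoxy-2-oxoethyl)oxane-2-carboxylate | CS(=O)(=O)OC1CCC[C@@](CC(=O)OC)(C(=O)OCC[Si](C)(C)C)O1 | intermediate (not isolated)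
11 | 2-(trimethylsilyl)ethyl (2R)-2-(2-methoxy-2-oxoethyl)-3,4-dihydro-2H-pyran-2-carboxylate | C1=CCC[C@@](CC(=O)OC)(C(=O)OCC[Si](C)(C)C)O1 | intermediate
12 | bromoform | BrC(Br)Br | starting material
13 | 2-(trimethylsilyl)ethyl (1R,3R,6S)-7,7-dibromo-3-(2-methoxy-2-oxoethyl)-2-oxabicyclo[4.1.0]heptane-3-carboxylate, cis-fused, CBr2 bridge anti to the CH2CO2Me arm (the (1S,3R,6R) diastereomer forms alongside) | BrC1(Br)[C@H]2CC[C@@](CC(=O)OC)(C(=O)OCC[Si](C)(C)C)O[C@@H]12 | intermediate
14 | (2R)-6-bromo-2-(2-methoxy-2-oxoethyl)-2-{[2-(trimethylsilyl)ethoxy]carbonyl}-3,4-dihydro-2H-oxepin-1-ium, the bromoallyl oxocarbenium ion | BrC1=CCC[C@@](CC(=O)OC)(C(=O)OCC[Si](C)(C)C)[O+]=C1 | intermediate (not isolated)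
15 | 2-(trimethylsilyl)ethyl (2R,7S)-6-bromo-7-methoxy-2-(2-methoxy-2-oxoethyl)-2,3,4,7-tetrahydrooxepine-2-carboxylate (the 7R epimer forms alongside) | BrC1=CCC[C@@](CC(=O)OC)(C(=O)OCC[Si](C)(C)C)O[C@@H]1OC | intermediate
16 | 2-(trimethylsilyl)ethyl (2R)-6-bromo-2-(2-methoxy-2-oxoethyl)-2,3,4,7-tetrahydrooxepine-2-carboxylate | BrC1=CCC[C@@](CC(=O)OC)(C(=O)OCC[Si](C)(C)C)OC1 | intermediate
17 | 5-bromo-2-methylpent-2-ene | CC(C)=CCCBr | starting material
18 | (2E)-5-bromo-2-methylpent-2-en-1-ol | C/C(=C\CCBr)CO | intermediate
19 | {[(2E)-5-bromo-2-methylpent-2-en-1-yl]oxy}triethylsilane | C/C(=C\CCBr)CO[Si](CC)(CC)CC | intermediate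
20 | bromo{(3E)-4-methyl-5-[(triethylsilyl)oxy]pent-3-en-1-yl}zinc | C/C(=C\CC[Zn]Br)CO[Si](CC)(CC)CC | intermediate (not isolated)
21 | 2-(trimethylsilyl)ethyl (2R)-2-(2-methoxy-2-oxoethyl)-6-{(3E)-4-methyl-5-[(triethylsilyl)oxy]pent-3-en-1-yl}-2,3,4,7-tetrahydrooxepine-2-carboxylate | C/C(=C\CCC1=CCC[C@@](CC(=O)OC)(C(=O)OCC[Si](C)(C)C)OC1)CO[Si](CC)(CC)CC | intermediate
22 | [(2R)-6-{(3E)-4-methyl-5-[(triethylsilyl)oxy]pent-3-en-1-yl}-2-{[2-(trimethylsilyl)ethoxy]carbonyl}-2,3,4,7-tetrahydrooxepin-2-yl]acetic acid | C/C(=C\CCC1=CCC[C@@](CC(=O)O)(C(=O)OCC[Si](C)(C)C)OC1)CO[Si](CC)(CC)CC | intermediate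
23 | 2-(trimethylsilyl)ethyl (2R)-2-(2-chloro-2-oxoethyl)-6-{(3E)-4-methyl-5-[(triethylsilyl)oxy]pent-3-en-1-yl}-2,3,4,7-tetrahydrooxepine-2-carboxylate | C/C(=C\CCC1=CCC[C@@](CC(=O)Cl)(C(=O)OCC[Si](C)(C)C)OC1)CO[Si](CC)(CC)CC | intermediate
24 | 2-bromobenzene-1,4-diol (bromohydroquinone) | Oc1ccc(O)c(Br)c1 | starting material
25 | 2-bromo-1,4-bis[(tert-butyldimethylsilyl)oxy]benzene | CC(C)(C)[Si](C)(C)Oc1ccc(O[Si](C)(C)C(C)(C)C)c(Br)c1 | intermediate
26 | {2,5-bis[(tert-butyldimethylsilyl)oxy]phenyl}lithium | [Li]c1cc(O[Si](C)(C)C(C)(C)C)ccc1O[Si](C)(C)C(C)(C)C | intermediate (not isolated)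
27 | {2,5-bis[(tert-butyldimethylsilyl)oxy]phenyl}zinc chloride | Cl[Zn]c1cc(O[Si](C)(C)C(C)(C)C)ccc1O[Si](C)(C)C(C)(C)C | intermediate (not isolated)
28 | 2-(trimethylsilyl)ethyl (2R)-2-(2-{2,5-bis[(tert-butyldimethylsilyl)oxy]phenyl}-2-oxoethyl)-6-{(3E)-4-methyl-5-[(triethylsilyl)oxy]pent-3-en-1-yl}-2,3,4,7-tetrahydrooxepine-2-carboxylate | C/C(=C\CCC1=CCC[C@@](CC(=O)c2cc(O[Si](C)(C)C(C)(C)C)ccc2O[Si](C)(C)C(C)(C)C)(C(=O)OCC[Si](C)(C)C)OC1)CO[Si](CC)(CC)CC | intermediate
29 | 2-(trimethylsilyl)ethyl (2R)-2-(2-{2,5-bis[(tert-butyldimethylsilyl)oxy]phenyl}-2-oxoethyl)-6-[(3E)-5-hydroxy-4-methylpent-3-en-1-yl]-2,3,4,7-tetrahydrooxepine-2-carboxylate | C/C(=C\CCC1=CCC[C@@](CC(=O)c2cc(O[Si](C)(C)C(C)(C)C)ccc2O[Si](C)(C)C(C)(C)C)(C(=O)OCC[Si](C)(C)C)OC1)CO | intermediate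
30 | (2E)-3-(4-hydroxyphenyl)prop-2-enoic acid (p-coumaric acid) | OC(=O)/C=C/c1ccc(O)cc1 | starting material
31 | tert-butyldimethylsilyl (2E)-3-{4-[(tert-butyldimethylsilyl)oxy]phenyl}prop-2-enoate | CC(C)(C)[Si](C)(C)OC(=O)/C=C/c1ccc(O[Si](C)(C)C(C)(C)C)cc1 | intermediate (not isolated)
32 | (2E)-3-{4-[(tert-butyldimethylsilyl)oxy]phenyl}prop-2-enoic acid | OC(=O)/C=C/c1ccc(O[Si](C)(C)C(C)(C)C)cc1 | intermediate
33 | 2-(trimethylsilyl)ethyl (2R)-2-(2-{2,5-bis[(tert-butyldimethylsilyl)oxy]phenyl}-2-oxoethyl)-6-{(3E)-5-[((2E)-3-{4-[(tert-butyldimethylsilyl)oxy]phenyl}prop-2-enoyl)oxy]-4-methylpent-3-en-1-yl}-2,3,4,7-tetrahydrooxepine-2-carboxylate | C/C(=C\CCC1=CCC[C@@](CC(=O)c2cc(O[Si](C)(C)C(C)(C)C)ccc2O[Si](C)(C)C(C)(C)C)(C(=O)OCC[Si](C)(C)C)OC1)COC(=O)/C=C/c1ccc(O[Si](C)(C)C(C)(C)C)cc1 | intermediate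
34 | (2R)-2-[2-(2,5-dihydroxyphenyl)-2-oxoethyl]-6-[(3E)-5-{[(2E)-3-(4-hydroxyphenyl)prop-2-enoyl]oxy}-4-methylpent-3-en-1-yl]-2,3,4,7-tetrahydrooxepine-2-carboxylic acid | C/C(=C\CCC1=CCC[C@@](CC(=O)c2cc(O)ccc2O)(C(=O)O)OC1)COC(=O)/C=C/c1ccc(O)cc1 | target

## Step count and risk

Total: 20 steps. Longest linear sequence: 16 steps (steps 1 to 9, 12, 13, 14, 16, 17, 19, 20).

Least certain steps:

Step 8 (key step). Most likely failures: the cyclopropane may collapse by another path, either proton loss from the allyl cation to a bromodiene or dehydrobromination to a cyclopropene that leads to ring-retained products. The cation may also be intercepted by the carbonyl oxygen of the C2 acetate arm. Both are more likely than usual here because the electron-poor C2 makes O1 a weaker donor and so slows the wanted ionisation. Fallback, a different one-carbon ring enlargement that sets out from dihydropyran 11 and returns at 21: hydroboration of the enol ether with BH3·THF at 0 °C and oxidation with NaBO3 would put a hydroxyl on C5 and give 2-(trimethylsilyl)ethyl (2R)-5-hydroxy-2-(2-methoxy-2-oxoethyl)oxane-2-carboxylate F1. Dess–Martin oxidation would give the 5-oxooxane F2. Insertion of (trimethylsilyl)diazomethane under BF3·OEt2, with migration of the carbon that is not bound to oxygen, would give the C-silylated 6-oxooxepane F3, and protodesilylation with PPTS in methanol the 6-oxooxepane F4. Kinetic deprotonation on the side away from oxygen with LiHMDS and trapping with PhNTf2 would give the enol triflate F5, which would replace bromide 16 in the coupling with zinc reagent 20 under the conditions of step 12 and give 21.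

Step 5. Most likely failure: formyl insertion at the internal carbon or isomerisation of the alkene away from the terminus, because the allyl group sits next to a crowded quaternary carbon with a coordinating hydroxyl. Fallback from 7 to 9: cross-metathesis of 7 with crotonaldehyde under second-generation Hoveyda–Grubbs catalyst would give 4-methyl 1-[2-(trimethylsilyl)ethyl] (2R)-2-hydroxy-2-[(2E)-4-oxobut-2-en-1-yl]butanedioate F6. Hydrogenation of its C=C bond over Pd/C in ethyl acetate would give aldehyde 8, which closes to lactol 9.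

Step 12. Most likely failure: β-hydride elimination from the alkylpalladium intermediate, which would lead to hydrodebromination of the ring and isomerised chain, or incomplete zinc insertion with protonolysis of the reagent. Fallback from 16 and 19 directly to 21 without a preformed organometallic: nickel-catalysed reductive cross-electrophile coupling of the two bromides (NiBr2(dme), 4,4'-di-tert-butyl-2,2'-bipyridine, Mn powder, NaI, DMA, rt to 40 °C), in which the alkyl partner enters as a radical; no new compound is made on the way.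

Step 16. Most likely failure: migration of the ortho silyl group from oxygen to carbon in aryllithium 26 before transmetalation, or slow transmetalation of the hindered arylzinc, which leaves the acylpalladium species time to decarbonylate. Fallback from acid 22 to 28: amide formation with N,O-dimethylhydroxylamine hydrochloride, EDC·HCl and N-methylmorpholine would give the Weinreb amide F7. The Grignard reagent F8, made from 25 with magnesium turnings and LiCl in THF, shows no silyl migration and would add to F7 at 0 °C to give ketone 28 through a stable chelate; the hindered silylethyl ester should not react.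

Step 20. Most likely failure: enolisation of the aryl ketone by basic fluoride and β-elimination of O1. This would open the oxepine and lose the C2 configuration on reclosure, or divert the material to a chromanone through the freed ortho phenoxide. Fallback from 33 to 34 in two stages, so that the ketone meets fluoride only in a buffered medium: KHF2 in methanol at rt would first remove the three aryl silyl ethers under weakly acidic conditions and give the triphenol silylethyl ester F9. The silylethyl ester would then be cleaved with TBAF buffered with AcOH in THF, the three phenols acting as additional proton sources, to give 34.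

## Further compounds

F1 | step 8 | 2-(trimethylsilyl)ethyl (2R)-5-hydroxy-2-(2-methoxy-2-oxoethyl)oxane-2-carboxylate (both C5 epimers) | OC1CC[C@@](CC(=O)OC)(C(=O)OCC[Si](C)(C)C)OC1
F2 | step 8 | 2-(trimethylsilyl)ethyl (2R)-2-(2-methoxy-2-oxoethyl)-5-oxooxane-2-carboxylate | O=C1CC[C@@](CC(=O)OC)(C(=O)OCC[Si](C)(C)C)OC1
F3 | step 8 | 2-(trimethylsilyl)ethyl (2R)-2-(2-methoxy-2-oxoethyl)-6-oxo-5-(trimethylsilyl)oxepane-2-carboxylate (both C5 epimers) | O=C1C([Si](C)(C)C)CC[C@@](CC(=O)OC)(C(=O)OCC[Si](C)(C)C)OC1
F4 | step 8 | 2-(trimethylsilyl)ethyl (2R)-2-(2-methoxy-2-oxoethyl)-6-oxooxepane-2-carboxylate | O=C1CCC[C@@](CC(=O)OC)(C(=O)OCC[Si](C)(C)C)OC1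
F5 | step 8 | 2-(trimethylsilyl)ethyl (2R)-2-(2-methoxy-2-oxoethyl)-6-[(trifluoromethanesulfonyl)oxy]-2,3,4,7-tetrahydrooxepine-2-carboxylate | O=S(=O)(OC1=CCC[C@@](CC(=O)OC)(C(=O)OCC[Si](C)(C)C)OC1)C(F)(F)F
F6 | step 5 | 4-methyl 1-[2-(trimethylsilyl)ethyl] (2R)-2-hydroxy-2-[(2E)-4-oxobut-2-en-1-yl]butanedioate | O=C/C=C/C[C@@](CC(=O)OC)(C(=O)OCC[Si](C)(C)C)O
F0 | step 12 | none | none
F7 | step 16 | 2-(trimethylsilyl)ethyl (2R)-2-{2-[methoxy(methyl)amino]-2-oxoethyl}-6-{(3E)-4-methyl-5-[(triethylsilyl)oxy]pent-3-en-1-yl}-2,3,4,7-tetrahydrooxepine-2-carboxylate | C/C(=C\CCC1=CCC[C@@](CC(=O)N(C)OC)(C(=O)OCC[Si](C)(C)C)OC1)CO[Si](CC)(CC)CC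
F8 | step 16 | {2,5-bis[(tert-butyldimethylsilyl)oxy]phenyl}magnesium bromide | Br[Mg]c1cc(O[Si](C)(C)C(C)(C)C)ccc1O[Si](C)(C)C(C)(C)C
F9 | step 20 | 2-(trimethylsilyl)ethyl (2R)-2-[2-(2,5-dihydroxyphenyl)-2-oxoethyl]-6-[(3E)-5-{[(2E)-3-(4-hydroxyphenyl)prop-2-enoyl]oxy}-4-methylpent-3-en-1-yl]-2,3,4,7-tetrahydrooxepine-2-carboxylate | C/C(=C\CCC1=CCC[C@@](CC(=O)c2cc(O)ccc2O)(C(=O)OCC[Si](C)(C)C)OC1)COC(=O)/C=C/c1ccc(O)cc1
A1 | alternative 1 | open-chain hydroxy enone: Z-allylic alcohol (C7 hydroxyl) linked through C5, C4 and C3 to the (E)-aroylacrylate at C2, silyl-protected as in 28 | OC/C(CC/C=C(\C)CO[Si](CC)(CC)CC)=C\CC/C(C(=O)OCC[Si](C)(C)C)=C\C(=O)c1cc(O[Si](C)(C)C(C)(C)C)ccc1O[Si](C)(C)C(C)(C)C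
A2 | alternative 1 | protected oxepine ketone with side-chain triethylsilyl ether, identical with 28 | C/C(=C\CCC1=CCC[C@@](CC(=O)c2cc(O[Si](C)(C)C(C)(C)C)ccc2O[Si](C)(C)C(C)(C)C)(C(=O)OCC[Si](C)(C)C)OC1)CO[Si](CC)(CC)CC
A3 | alternative 2 | 2-(trimethylsilyl)ethyl (2R)-2-[(2-{2,5-bis[(tert-butyldimethylsilyl)oxy]phenyl}-1,3-dioxolan-2-yl)methyl]-7-diazo-2-hydroxy-6-oxoheptanoate | [N-]=[N+]=CC(=O)CCC[C@@](CC1(OCCO1)c1cc(O[Si](C)(C)C(C)(C)C)ccc1O[Si](C)(C)C(C)(C)C)(C(=O)OCC[Si](C)(C)C)O
A4 | alternative 2 | 2-(trimethylsilyl)ethyl (2R)-2-[(2-{2,5-bis[(tert-butyldimethylsilyl)oxy]phenyl}-1,3-dioxolan-2-yl)methyl]-6-oxooxepane-2-carboxylate | O=C1CCC[C@@](CC2(OCCO2)c2cc(O[Si](C)(C)C(C)(C)C)ccc2O[Si](C)(C)C(C)(C)C)(C(=O)OCC[Si](C)(C)C)OC1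
A5 | alternative 3 | methoxymethyl ether of the C2 hydroxyl carrying the (Z)-vinylsilane at C5=C6, the aryl ketone, the silylethyl ester and the silylated cinnamate | C/C(=C\CC/C([Si](C)(C)C)=C/CC[C@@](CC(=O)c1cc(O[Si](C)(C)C(C)(C)C)ccc1O[Si](C)(C)C(C)(C)C)(C(=O)OCC[Si](C)(C)C)OCOC)COC(=O)/C=C/c1ccc(O[Si](C)(C)C(C)(C)C)cc1
A6 | alternative 3 | fully silyl-protected target, identical with 33 | C/C(=C\CCC1=CCC[C@@](CC(=O)c2cc(O[Si](C)(C)C(C)(C)C)ccc2O[Si](C)(C)C(C)(C)C)(C(=O)OCC[Si](C)(C)C)OC1)COC(=O)/C=C/c1ccc(O[Si](C)(C)C(C)(C)C)cc1
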